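**Strategy.** Each half of the target is a trans-fused 2,2,5a-trimethyl-perhydro-1-benzoxepine (oxepane ring A, cyclohexane ring B). Its O1–C2(Me2)–C3(OH) unit and its C5a–C6 bond reveal a 1,5-diepoxide plus an enol nucleophile. The route is iterative: one geranyl β-ketophosphonate is used twice (olefination, Shi epoxidation, hydrosilylation, cyclization). In the key step a silyl triflate turns the acyclic diepoxy silyl enol ether 16, which already carries the finished diacetate half, into the second bicycle. The inner epoxide oxygen attacks C2 of the terminal epoxide (O1–C2 bond) and the enol ether closes ring B at C5a, giving both rings and the free C3 hydroxyl in one operation.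

Key step: step 13

Remark: locants O1, C2, C3, C5a, C6, C7, C9a are those of the 1-benzoxepine skeleton of each bicycle; the D-fructose-derived Shi ketone is taken to give the (R)-configured epoxides of (E)-trisubstituted olefins, which is the sense both halves require.

Step 1
Reactants: 1 geranyl bromide; 2 dimethyl (2-oxopropyl)phosphonate
Product: 3 dimethyl [(5E)-6,10-dimethyl-2-oxoundeca-5,9-dien-1-yl]phosphonate
Conditions: NaH, THF, 0 °C; n-BuLi, 0 °C; then 1, 0 °C → rt
Reagents that add atoms: none
Why: γ-Alkylation of the β-ketophosphonate dianion should take place at the more reactive terminal carbanion by direct SN2 displacement of the allylic bromide, with the (E)-olefin retained.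

Step 2
Reactants: 3 dienyl β-ketophosphonate; 4 (benzyloxy)acetaldehyde
Product: 5 (2E,7E)-1-(benzyloxy)-8,12-dimethyltrideca-2,7,11-trien-4-one
Conditions: LiCl, i-Pr2NEt, MeCN, rt
Reagents that add atoms: none
Why: Horner–Wadsworth–Emmons olefination under Masamune–Roush conditions should give the (E)-enone, and the mild base tolerates the α-alkoxy aldehyde.

Step 3
Reactants: 5 trienone
Product: 6 (2E,7R,8R,11R)-1-(benzyloxy)-7,8:11,12-diepoxy-8,12-dimethyltridec-2-en-4-one
Conditions: D-fructose-derived Shi ketone (0.4 equiv), Oxone (2KHSO5·KHSO4·K2SO4), K2CO3, Bu4NHSO4, Na2B4O7/Na2EDTA buffer, MeCN/CH2(OMe)2/H2O, 0 °C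
Reagents that add atoms: potassium peroxymonosulfate (active salt of Oxone), [K+].[O-]S(=O)(=O)OO
Why: Shi asymmetric epoxidation should oxidize only the two electron-rich trisubstituted olefins through the spiro transition state of the chiral dioxirane, which sets the three (R) centers by catalyst control, while the electron-poor enone olefin is left.

Step 4
Reactants: 6 diepoxy enone
Product: 7 (3Z,7R,8R,11R)-1-(benzyloxy)-7,8:11,12-diepoxy-8,12-dimethyl-4-(triethylsilyloxy)tridec-3-ene
Conditions: Et3SiH, RhCl(PPh3)3 (2 mol %), THF, 50 °C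
Reagents that add atoms: triethylsilane, CC[SiH](CC)CC
Why: Rhodium-catalysed 1,4-hydrosilylation of the s-cis enone should deliver hydride to the β-carbon and silicon to oxygen, giving the regiodefined (Z)-silyl enol ether under neutral conditions that spare the epoxides.

Step 5
Reactants: 7 diepoxy silyl enol ether
Product: 9 bicyclic hydroxy ketone of the acetate half, via triethylsilyl ether 8 (not isolated)
Conditions: TESOTf (0.3 equiv), 2,6-di-tert-butyl-4-methylpyridine, CH2Cl2, −78 °C; then HF·pyridine, THF, 0 °C
Reagents that add atoms: none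
Why: The silyl-triflate-promoted tandem oxa-/carbacyclization (endo opening of the terminal epoxide by the inner epoxide oxygen, then 6-(enolendo)-exo-tet capture of the epoxonium ion by the enol ether) should give the trans-fused bicycle, in which C3 and C9a keep the Shi configuration, C5a is set by inversion and the epimerizable C6 side chain takes the equatorial position, and fluoride then frees the C3 hydroxyl.

Step 6
Reactants: 9 bicyclic hydroxy ketone
Product: 10 (3R,5aR,6R,7S,9aR)-6-[2-(benzyloxy)ethyl]-2,2,5a,7-tetramethyldecahydro-1-benzoxepine-3,7-diol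
Conditions: MeMgBr (3 equiv), THF, −78 → 0 °C
Reagents that add atoms: methylmagnesium bromide, C[Mg]Br
Why: Grignard addition should occur from the equatorial direction because the axial path is blocked by the 1,3-diaxial angular methyl group at C5a, which sets C7 with an axial hydroxyl (7S); the first equivalent only deprotonates the C3 hydroxyl.

Step 7
Reactants: 10 diol
Product: 11 (3R,5aR,6R,7S,9aR)-6-[2-(benzyloxy)ethyl]-2,2,5a,7-tetramethyldecahydro-1-benzoxepine-3,7-diyl diacetate
Conditions: Ac2O, Et3N, DMAP, CH2Cl2, 40 °C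
Reagents that add atoms: acetic anhydride, CC(=O)OC(C)=O
Why: DMAP-catalysed acylation through the N-acetylpyridinium ion should esterify the secondary and, more slowly, the tertiary hydroxyl without touching the benzyl ether or any stereocenter.

Step 8
Reactants: 11 benzyl ether diacetate
Product: 12 (3R,5aR,6R,7S,9aR)-6-(2-hydroxyethyl)-2,2,5a,7-tetramethyldecahydro-1-benzoxepine-3,7-diyl diacetate
Conditions: H2 (1 atm), 10% Pd/C, EtOAc, rt
Reagents that add atoms: none
Why: Catalytic hydrogenolysis should cleave the benzyl ether cleanly, since the molecule holds no olefin at this stage and the acetates are inert.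

Step 9
Reactants: 12 primary alcohol
Product: 13 (3R,5aR,6R,7S,9aR)-6-(2-oxoethyl)-2,2,5a,7-tetramethyldecahydro-1-benzoxepine-3,7-diyl diacetate
Conditions: Dess–Martin periodinane, CH2Cl2, rt
Reagents that add atoms: none
Why: Dess–Martin oxidation should give the aldehyde under near-neutral conditions without epimerization or acetate migration.

Step 10
Reactants: 13 aldehyde; 3 dienyl β-ketophosphonate
Product: 14 (E)-enone carrying the geranyl chain and the diacetate bicycle
Conditions: LiCl, i-Pr2NEt, MeCN, rt
Reagents that add atoms: none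
Why: A second Horner–Wadsworth–Emmons olefination under Masamune–Roush conditions should join the two parts as the (E)-enone and is mild enough for both acetates.

Step 11
Reactants: 14 trienone
Product: 15 (7R,8R,11R)-diepoxy enone
Conditions: D-fructose-derived Shi ketone (0.4 equiv), Oxone (2KHSO5·KHSO4·K2SO4), K2CO3, Bu4NHSO4, Na2B4O7/Na2EDTA buffer, MeCN/CH2(OMe)2/H2O, 0 °C
Reagents that add atoms: potassium peroxymonosulfate (active salt of Oxone), [K+].[O-]S(=O)(=O)OO
Why: Shi asymmetric epoxidation should again oxidize only the two trisubstituted olefins under catalyst control, setting the three (R) centers of the second half independently of the remote bicycle.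

Step 12
Reactants: 15 diepoxy enone
Product: 16 (Z)-triethylsilyl enol ether of the diepoxide
Conditions: Et3SiH, RhCl(PPh3)3 (2 mol %), THF, 50 °C
Reagents that add atoms: triethylsilane, CC[SiH](CC)CC
Why: Rhodium-catalysed 1,4-hydrosilylation should convert the enone into the regiodefined (Z)-silyl enol ether, with epoxides and acetates untouched.

Step 13
Reactants: 16 diepoxy silyl enol ether
Product: 18 bicyclic hydroxy ketone of the methylidene half joined to the diacetate half, via triethylsilyl ether 17 (not isolated)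
Conditions: TESOTf (0.3 equiv), 2,6-di-tert-butyl-4-methylpyridine, CH2Cl2, −78 °C; then HF·pyridine, THF, 0 °C
Reagents that add atoms: none
Why: The silyl triflate silylates the oxygen of the terminal epoxide, the oxygen of the inner epoxide opens it at the tertiary carbon C2 (this forms the O1–C2 ether bond and a bicyclic epoxonium ion), the (Z)-silyl enol ether attacks the quaternary carbon of the epoxonium ion anti to the leaving oxygen, and the silyloxocarbenium ion gives its silyl group back to triflate, which returns the promoter. The closest known reaction type is the silyl-triflate-promoted tandem oxa-/carbacyclization of 1,5-diepoxides ended by an enol silane, known from bio-inspired syntheses of oxepane-fused terpenoids. Oxepane ring A is closed in the endo mode (6-endo opening of the terminal epoxide to the fused epoxonium ion, whose C–O cleavage leaves the seven-membered ether) and cyclohexanone ring B by a 6-(enolendo)-exo-tet closure. C3 and C9a keep the configurations from the Shi epoxidation because their C–O bonds are not broken, C5a is set by inversion at the epoxonium carbon, which enforces the trans ring fusion with an axial methyl group, and C6 is set by the chair transition state of the (Z)-enol ether and, lying next to the ketone, can also settle in the equatorial position by enolization. The step needs initiation at the terminal epoxide, attack at its tertiary carbon and capture by carbon instead of by triflate or an acetate; the tertiary carbon of each trisubstituted epoxide carries the positive charge best, the enol ether carbon sits in reach of a six-membered chair, and the hindered base at −78 °C keeps both acetates and the finished oxepane silent. HF·pyridine then cleaves the triethylsilyl ether 17 to the free C3 hydroxyl.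

Step 14
Reactants: 18 bicyclic hydroxy ketone
Product: 19 target CNP0412606.2
Conditions: Zn, CH2Br2, TiCl4, THF/CH2Cl2, 0 °C → rt
Reagents that add atoms: dibromomethane, BrCBr
Why: Takai–Lombardo methylenation should convert the hindered, enolizable ketone into the exocyclic methylene with a non-basic titanium–zinc reagent that leaves the acetates, the free hydroxyl and the C6 configuration alone.

**Compound list**

1 | geranyl bromide, (2E)-1-bromo-3,7-dimethylocta-2,6-diene | CC(C)=CCC/C(C)=C/CBr | starting material
2 | dimethyl (2-oxopropyl)phosphonate | COP(=O)(OC)CC(C)=O | starting material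
3 | dimethyl [(5E)-6,10-dimethyl-2-oxoundeca-5,9-dien-1-yl]phosphonate | COP(=O)(OC)CC(=O)CC/C=C(\C)CCC=C(C)C | intermediate
4 | (benzyloxy)acetaldehyde | O=CCOCc1ccccc1 | starting material
5 | (2E,7E)-1-(benzyloxy)-8,12-dimethyltrideca-2,7,11-trien-4-one | O=C(/C=C/COCc1ccccc1)CC/C=C(\C)CCC=C(C)C | intermediate
6 | (2E,7R,8R,11R)-1-(benzyloxy)-7,8:11,12-diepoxy-8,12-dimethyltridec-2-en-4-one | O=C(/C=C/COCc1ccccc1)CC[C@H]1O[C@]1(C)CC[C@H]1OC1(C)C | intermediate
7 | (3Z,7R,8R,11R)-1-(benzyloxy)-7,8:11,12-diepoxy-8,12-dimethyl-4-(triethylsilyloxy)tridec-3-ene | CC[Si](CC)(CC)O/C(=C\CCOCc1ccccc1)CC[C@H]1O[C@]1(C)CC[C@H]1OC1(C)C | intermediate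
8 | (3R,5aR,6R,9aR)-6-[2-(benzyloxy)ethyl]-2,2,5a-trimethyl-3-(triethylsilyloxy)octahydro-1-benzoxepin-7(2H)-one | c1ccccc1COCC[C@@H]1[C@@]2(C)CC[C@@H](O[Si](CC)(CC)CC)C(C)(C)O[C@@H]2CCC1=O | intermediate (not isolated)
9 | (3R,5aR,6R,9aR)-6-[2-(benzyloxy)ethyl]-3-hydroxy-2,2,5a-trimethyloctahydro-1-benzoxepin-7(2H)-one | c1ccccc1COCC[C@@H]1[C@@]2(C)CC[C@@H](O)C(C)(C)O[C@@H]2CCC1=O | intermediate
10 | (3R,5aR,6R,7S,9aR)-6-[2-(benzyloxy)ethyl]-2,2,5a,7-tetramethyldecahydro-1-benzoxepine-3,7-diol | c1ccccc1COCC[C@@H]1[C@@]2(C)CC[C@@H](O)C(C)(C)O[C@@H]2CC[C@]1(C)O | intermediate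
11 | (3R,5aR,6R,7S,9aR)-6-[2-(benzyloxy)ethyl]-2,2,5a,7-tetramethyldecahydro-1-benzoxepine-3,7-diyl diacetate | c1ccccc1COCC[C@@H]1[C@@]2(C)CC[C@@H](OC(C)=O)C(C)(C)O[C@@H]2CC[C@]1(C)OC(C)=O | intermediate
12 | (3R,5aR,6R,7S,9aR)-6-(2-hydroxyethyl)-2,2,5a,7-tetramethyldecahydro-1-benzoxepine-3,7-diyl diacetate | OCC[C@@H]1[C@@]2(C)CC[C@@H](OC(C)=O)C(C)(C)O[C@@H]2CC[C@]1(C)OC(C)=O | intermediate
13 | (3R,5aR,6R,7S,9aR)-6-(2-oxoethyl)-2,2,5a,7-tetramethyldecahydro-1-benzoxepine-3,7-diyl diacetate | O=CC[C@@H]1[C@@]2(C)CC[C@@H](OC(C)=O)C(C)(C)O[C@@H]2CC[C@]1(C)OC(C)=O | intermediate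
14 | (3R,5aR,6R,7S,9aR)-6-[(2E,7E)-8,12-dimethyl-4-oxotrideca-2,7,11-trien-1-yl]-2,2,5a,7-tetramethyldecahydro-1-benzoxepine-3,7-diyl diacetate | CC(C)=CCC/C(C)=C/CCC(=O)/C=C/C[C@@H]1[C@@]2(C)CC[C@@H](OC(C)=O)C(C)(C)O[C@@H]2CC[C@]1(C)OC(C)=O | intermediate
15 | (3R,5aR,6R,7S,9aR)-6-[(2E,7R,8R,11R)-7,8:11,12-diepoxy-8,12-dimethyl-4-oxotridec-2-en-1-yl]-2,2,5a,7-tetramethyldecahydro-1-benzoxepine-3,7-diyl diacetate | CC1(C)O[C@@H]1CC[C@@]1(C)O[C@@H]1CCC(=O)/C=C/C[C@@H]1[C@@]2(C)CC[C@@H](OC(C)=O)C(C)(C)O[C@@H]2CC[C@]1(C)OC(C)=O | intermediate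
16 | (3R,5aR,6R,7S,9aR)-6-[(3Z,7R,8R,11R)-7,8:11,12-diepoxy-8,12-dimethyl-4-(triethylsilyloxy)tridec-3-en-1-yl]-2,2,5a,7-tetramethyldecahydro-1-benzoxepine-3,7-diyl diacetate | CC1(C)O[C@@H]1CC[C@@]1(C)O[C@@H]1CC/C(O[Si](CC)(CC)CC)=C/CC[C@@H]1[C@@]2(C)CC[C@@H](OC(C)=O)C(C)(C)O[C@@H]2CC[C@]1(C)OC(C)=O | intermediate
17 | (3R,5aR,6R,7S,9aR)-6-{2-[(3R,5aR,6R,9aR)-2,2,5a-trimethyl-7-oxo-3-(triethylsilyloxy)decahydro-1-benzoxepin-6-yl]ethyl}-2,2,5a,7-tetramethyldecahydro-1-benzoxepine-3,7-diyl diacetate | O=C1CC[C@H]2OC(C)(C)[C@H](O[Si](CC)(CC)CC)CC[C@]2(C)[C@H]1CC[C@@H]1[C@@]2(C)CC[C@@H](OC(C)=O)C(C)(C)O[C@@H]2CC[C@]1(C)OC(C)=O | intermediate (not isolated)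
18 | (3R,5aR,6R,7S,9aR)-6-{2-[(3R,5aR,6R,9aR)-3-hydroxy-2,2,5a-trimethyl-7-oxodecahydro-1-benzoxepin-6-yl]ethyl}-2,2,5a,7-tetramethyldecahydro-1-benzoxepine-3,7-diyl diacetate | O=C1CC[C@H]2OC(C)(C)[C@H](O)CC[C@]2(C)[C@H]1CC[C@@H]1[C@@]2(C)CC[C@@H](OC(C)=O)C(C)(C)O[C@@H]2CC[C@]1(C)OC(C)=O | intermediate
19 | CNP0412606.2, (3R,5aR,6R,7S,9aR)-6-{2-[(3R,5aR,6S,9aR)-3-hydroxy-2,2,5a-trimethyl-7-methylidenedecahydro-1-benzoxepin-6-yl]ethyl}-2,2,5a,7-tetramethyldecahydro-1-benzoxepine-3,7-diyl diacetate | C=C1CC[C@H]2OC(C)(C)[C@H](O)CC[C@]2(C)[C@H]1CC[C@@H]1[C@@]2(C)CC[C@@H](OC(C)=O)C(C)(C)O[C@@H]2CC[C@]1(C)OC(C)=O | target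

**Step count.** Total: 14 steps. Longest linear sequence: 14 steps (from 1 and 2 to 19); phosphonate 3 is used in steps 2 and 10.

**Steps most likely to fail**

Step 13 (key cascade). The labile silyl enol ether may be lost by protodesilylation or silyl exchange before the epoxonium ion has formed, and the epoxonium ion may then be captured by the enol oxygen or by triflate instead of by carbon. The fallback sets out from diepoxy enone 15 and replaces the enol ether by a purely carbon-centred allylsilane terminator, which also removes the need for step 14. Conjugate reduction of 15 with LiBH(s-Bu)3 in THF at −78 °C and trapping of the (Z)-enolate with N-(5-chloro-2-pyridyl)bis(trifluoromethanesulfonimide) should give the (Z)-enol triflate F1. Negishi coupling of F1 with Me3SiCH2ZnCl and Pd(PPh3)4 in THF should give, with retention of olefin geometry, the allylsilane F2. Treatment of F2 with TMSOTf and 2,6-di-tert-butyl-4-methylpyridine in CH2Cl2 at −78 °C should run the same oxa-/carbacyclization, now ended by loss of silicon from the β-silyl cation, and give the trimethylsilyl ether F3 with the exocyclic methylene in place. HF·pyridine in the same flask should free the C3 hydroxyl, and the route is rejoined at target 19.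

Step 14 (methylenation). Addition of the methylene reagent to the hindered ketone may be slow, and prolonged contact with the Lewis-acidic titanium species may ionize the tertiary acetate. The fallback sets out from 18 and uses a two-stage Peterson olefination. Me3SiCH2MgCl with CeCl3 in THF at −78 °C should add to the ketone only and give the β-hydroxysilane F4, whose new carbinol configuration is without consequence. HF·pyridine in THF should then bring about the elimination and return the route at target 19.

Step 7 (diacetylation). Acylation of the axial tertiary hydroxyl, which is 1,3-diaxial to the angular methyl group, may stay incomplete, and forcing it may cause elimination to an olefin. The fallback sets out from ketone 9 and forms the tertiary acetate from the alkoxide instead of from the alcohol. After the MeMgBr addition of step 6, Ac2O is added to the cold solution of the bis(magnesium alkoxide) before work-up. This should acylate both oxygens and return the route at diacetate 11, merging steps 6 and 7.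

**Further compounds**

F1 | step 13 | (Z)-enol triflate: 16 with trifluoromethanesulfonyloxy in place of triethylsilyloxy | CC1(C)O[C@@H]1CC[C@@]1(C)O[C@@H]1CC/C(OS(=O)(=O)C(F)(F)F)=C/CC[C@@H]1[C@@]2(C)CC[C@@H](OC(C)=O)C(C)(C)O[C@@H]2CC[C@]1(C)OC(C)=O
F2 | step 13 | allylsilane: 16 with (trimethylsilyl)methyl in place of triethylsilyloxy, the silylmethyl group cis to the chain that leads to the diacetate bicycle | CC1(C)O[C@@H]1CC[C@@]1(C)O[C@@H]1CC/C(C[Si](C)(C)C)=C/CC[C@@H]1[C@@]2(C)CC[C@@H](OC(C)=O)C(C)(C)O[C@@H]2CC[C@]1(C)OC(C)=O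
F3 | step 13 | C3 trimethylsilyl ether of target 19 (not isolated) | C=C1CC[C@H]2OC(C)(C)[C@H](O[Si](C)(C)C)CC[C@]2(C)[C@H]1CC[C@@H]1[C@@]2(C)CC[C@@H](OC(C)=O)C(C)(C)O[C@@H]2CC[C@]1(C)OC(C)=O
F4 | step 14 | β-hydroxysilane: 18 with C7(OH)CH2SiMe3 in place of the ketone, configuration at the new carbinol carbon open | C[Si](C)(C)CC1(O)CC[C@H]2OC(C)(C)[C@H](O)CC[C@]2(C)[C@H]1CC[C@@H]1[C@@]2(C)CC[C@@H](OC(C)=O)C(C)(C)O[C@@H]2CC[C@]1(C)OC(C)=O
F0 | step 7 | none | none
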